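**Plan**

Ring A is the benzo ring of the coumarin (C4a, C5–C8, C8a), ring B the 2,4-dihydroxyphenyl group on C3, ring C the pyranone (O1, C2, C3, C4, C4a, C8a).
- Retrosynthesis: the three MOM ethers come off last. Ring C is then opened at the lactone bond O1–C8a, leaving C8a–H and a free carboxyl group, that is, a 2,3-diarylacrylic acid. The acid is cut at C3=C4 into a ring B arylacetic acid and a ring A benzaldehyde, and the C8–CMe2 bond is traced back to an O-prenyl ether (aromatic Claisen shift).
- Forward: the ring A aldehyde is built (O-prenylation, Claisen, MOM), the ring B acid is protected, the two are joined by Perkin condensation (C3=C4), ring C is closed last by photocatalytic dehydrogenative lactonisation, and the MOM groups are removed.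
- Enabling feature: in the open acid C8a is the only hydrogen-bearing carbon next to C4a (C5 carries the methoxy group). Ring A is an easily oxidised resorcinol diether in which C4a is ortho to the C5 methoxy and para to the C7 oxygen, while C8a itself is meta to both oxygens. The carboxyl oxygen can therefore be delivered to the C4a/C8a edge and end as O1 on an unfunctionalised C8a.
- Stereochemistry: the target has no stereocentre. The only stereo-element on the way is the alkene geometry of the acid, (E) from the Perkin step and turned to (Z) by the photocatalyst in the key step.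

Key step: step 7

Remark on the chemistry: the ring B acid is bought as its methyl ester (methyl 2,4-dihydroxyphenylacetate), because the free 2-hydroxy acid tends to close to a benzofuranone when its phenols are alkylated.

**Route**

Step 1
Reactants: 1 4-hydroxy-2-methoxybenzaldehyde; 2 prenyl bromide (1-bromo-3-methylbut-2-ene)
Product: 3 2-methoxy-4-[(3-methylbut-2-en-1-yl)oxy]benzaldehyde
Conditions: K2CO3, acetone, reflux
Reagents that add atoms: none
Why: Williamson etherification, in which the acidic para-formyl phenoxide displaces bromide from the primary allylic halide at oxygen while the aldehyde is inert to carbonate.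

Step 2
Reactants: 3 2-methoxy-4-[(3-methylbut-2-en-1-yl)oxy]benzaldehyde
Product: 5 4-hydroxy-2-methoxy-5-(2-methylbut-3-en-2-yl)benzaldehyde, via Claisen dienone 4 (not isolated)
Conditions: EtOH/H2O (4:1), 130 °C, sealed tube
Reagents that add atoms: none
Why: Water-accelerated aromatic Claisen rearrangement, whose [3,3] shift inverts the prenyl unit so that its tertiary carbon bonds to the ring; it should go to C5 (the later C8 of the coumarin) because C3 is flanked by two oxygen substituents, and tautomerisation of dienone 4 restores the phenol.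

Step 3
Reactants: 5 4-hydroxy-2-methoxy-5-(2-methylbut-3-en-2-yl)benzaldehyde
Product: 6 2-methoxy-4-(methoxymethoxy)-5-(2-methylbut-3-en-2-yl)benzaldehyde
Conditions: MOMCl, i-Pr2NEt, CH2Cl2, 0 °C to 40 °C
Reagents that add atoms: chloromethyl methyl ether (MOMCl), COCCl
Why: Standard MOM protection by O-alkylation of the acidic para-formyl phenol, giving an acetal that tolerates the basic condensation and the photooxidation to come.

Step 4
Reactants: 7 methyl 2,4-dihydroxyphenylacetate
Product: 8 methyl 2-[2,4-bis(methoxymethoxy)phenyl]acetate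
Conditions: MOMCl, i-Pr2NEt, CH2Cl2, 0 °C to rt
Reagents that add atoms: chloromethyl methyl ether (MOMCl), COCCl
Why: Standard MOM protection of both phenols under a hindered amine base that does not enolise the ester, which removes the 2-hydroxyl that would otherwise lactonise onto the side chain.

Step 5
Reactants: 8 methyl 2-[2,4-bis(methoxymethoxy)phenyl]acetate
Product: 9 2-[2,4-bis(methoxymethoxy)phenyl]acetic acid
Conditions: LiOH, THF/MeOH/H2O, rt; then 1 M HCl to pH 4, 0 °C
Reagents that add atoms: water (delivered as aqueous LiOH), O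
Why: Ester saponification by acyl–oxygen cleavage; the MOM acetals are inert to hydroxide and should survive brief cold acidification to pH 4.

Step 6
Reactants: 6 2-methoxy-4-(methoxymethoxy)-5-(2-methylbut-3-en-2-yl)benzaldehyde; 9 2-[2,4-bis(methoxymethoxy)phenyl]acetic acid
Product: 11 (E)-2-[2,4-bis(methoxymethoxy)phenyl]-3-[2-methoxy-4-(methoxymethoxy)-5-(2-methylbut-3-en-2-yl)phenyl]prop-2-enoic acid, via mixed acetic anhydride 10 (not isolated)
Conditions: Ac2O, Et3N, 110 °C; then H2O, 60 °C
Reagents that add atoms: none
Why: Perkin condensation, in which the amine enolises the mixed anhydride of the arylacetic acid, the enolate adds to the aldehyde and acetate is eliminated to give the α-arylcinnamic acid with the two aryl rings cis ((E), carboxyl trans to ring A), released from anhydride 10 by water; the amine-buffered medium should spare the MOM acetals, and the alkene geometry is not critical because step 7 begins with photoisomerisation.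

Step 7
Reactants: 11 (E)-2-[2,4-bis(methoxymethoxy)phenyl]-3-[2-methoxy-4-(methoxymethoxy)-5-(2-methylbut-3-en-2-yl)phenyl]prop-2-enoic acid
Product: 13 3-[2,4-bis(methoxymethoxy)phenyl]-5-methoxy-7-(methoxymethoxy)-8-(2-methylbut-3-en-2-yl)-2H-chromen-2-one, via (Z)-acid 12 (not isolated)
Conditions: (−)-riboflavin (5 mol %), O2 (1 atm), MeCN/MeOH (1:1), 402 nm LED, rt
Reagents that add atoms: none
Why: Photoexcited riboflavin first transfers triplet energy to the stilbene-like alkene of 11 and populates the (Z)-acid 12, in which the carboxyl group lies beside ring A; single-electron oxidation of 12 by the excited flavin (ring A radical cation, or the carboxyl radical derived from it) lets the carboxyl oxygen bond to ring A, and a second oxidation with loss of the C8a proton rearomatises the ring while O2 returns the reduced flavin to its resting state and ends as H2O2. The closest known reaction type is the riboflavin-photocatalysed isomerisation and oxidative cyclisation of (E)-cinnamic acids to coumarins, with the oxidative lactonisation of biaryl-2-carboxylic acids as a mechanistic relative. Ring C is closed by O1–C8a bond formation in a net 6-endo sense, reached either by direct attack at C8a or, more likely in view of where the charge sits, by 5-exo spiro attack at C4a followed by a 1,2-shift of the acyloxy oxygen to C8a. No stereocentre is created. The step needs attack on ring A and not ring B, and bond formation at C8a and not C5: only ring A offers an oxygen-activated carbon (C4a, ortho to the C5 methoxy and para to the C7 oxygen) within reach of a five-membered transition state, and of the two carbons next to C4a only C8a carries a hydrogen whose loss restores the aromatic ring, so addition at the methoxy-bearing C5 should be a reversible dead end. The quaternary allylic carbon leaves the vinyl group without allylic hydrogen, which should keep it out of ene reactions with singlet oxygen.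

Step 8
Reactants: 13 3-[2,4-bis(methoxymethoxy)phenyl]-5-methoxy-7-(methoxymethoxy)-8-(2-methylbut-3-en-2-yl)-2H-chromen-2-one
Product: 14 3-(2,4-dihydroxyphenyl)-7-hydroxy-5-methoxy-8-(2-methylbut-3-en-2-yl)-2H-chromen-2-one
Conditions: HCl (1 M in MeOH), 40 °C
Reagents that add atoms: none
Why: Acid-catalysed acetal exchange with methanol removes the three MOM groups as dimethoxymethane; the lactone, the aryl methyl ether and the monosubstituted alkene (whose protonation would need a secondary cation) should be stable to dilute acid at this temperature.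

**Compound list**

1 | 4-hydroxy-2-methoxybenzaldehyde | COc1cc(O)ccc1C=O | starting material
2 | prenyl bromide (1-bromo-3-methylbut-2-ene) | CC(C)=CCBr | starting material
3 | 2-methoxy-4-[(3-methylbut-2-en-1-yl)oxy]benzaldehyde | COc1cc(OCC=C(C)C)ccc1C=O | intermediate
4 | 6-methoxy-3-(2-methylbut-3-en-2-yl)-4-oxocyclohexa-1,5-diene-1-carbaldehyde (racemic, transient Claisen dienone) | COC1=CC(=O)C(C(C)(C)C=C)C=C1C=O | intermediate
5 | 4-hydroxy-2-methoxy-5-(2-methylbut-3-en-2-yl)benzaldehyde | COc1cc(O)c(C(C)(C)C=C)cc1C=O | intermediate
6 | 2-methoxy-4-(methoxymethoxy)-5-(2-methylbut-3-en-2-yl)benzaldehyde | COc1cc(OCOC)c(C(C)(C)C=C)cc1C=O | intermediate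
7 | methyl 2,4-dihydroxyphenylacetate | COC(=O)Cc1ccc(O)cc1O | starting material
8 | methyl 2-[2,4-bis(methoxymethoxy)phenyl]acetate | COC(=O)Cc1ccc(OCOC)cc1OCOC | intermediate
9 | 2-[2,4-bis(methoxymethoxy)phenyl]acetic acid | OC(=O)Cc1ccc(OCOC)cc1OCOC | intermediate
10 | acetic (E)-2-[2,4-bis(methoxymethoxy)phenyl]-3-[2-methoxy-4-(methoxymethoxy)-5-(2-methylbut-3-en-2-yl)phenyl]prop-2-enoic anhydride | CC(=O)OC(=O)/C(c1ccc(OCOC)cc1OCOC)=C/c1cc(C(C)(C)C=C)c(OCOC)cc1OC | intermediate
11 | (E)-2-[2,4-bis(methoxymethoxy)phenyl]-3-[2-methoxy-4-(methoxymethoxy)-5-(2-methylbut-3-en-2-yl)phenyl]prop-2-enoic acid | OC(=O)/C(c1ccc(OCOC)cc1OCOC)=C/c1cc(C(C)(C)C=C)c(OCOC)cc1OC | intermediate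
12 | (Z)-2-[2,4-bis(methoxymethoxy)phenyl]-3-[2-methoxy-4-(methoxymethoxy)-5-(2-methylbut-3-en-2-yl)phenyl]prop-2-enoic acid | OC(=O)/C(c1ccc(OCOC)cc1OCOC)=C\c1cc(C(C)(C)C=C)c(OCOC)cc1OC | intermediate
13 | 3-[2,4-bis(methoxymethoxy)phenyl]-5-methoxy-7-(methoxymethoxy)-8-(2-methylbut-3-en-2-yl)-2H-chromen-2-one | C=CC(C)(C)c1c(OCOC)cc(OC)c2cc(-c3ccc(OCOC)cc3OCOC)c(=O)oc12 | intermediate
14 | 3-(2,4-dihydroxyphenyl)-7-hydroxy-5-methoxy-8-(2-methylbut-3-en-2-yl)-2H-chromen-2-one | C=CC(C)(C)c1c(O)cc(OC)c2cc(-c3ccc(O)cc3O)c(=O)oc12 | target

**Step count and risks**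

Total steps: 8. Longest linear sequence: 6 (steps 1, 2, 3, 6, 7, 8); steps 4 and 5 form the second branch.

Step 7. The oxidation may leave the intended path at the spirocyclic stage: the C7 oxygen may shed its MOM group to give a dearomatised spirodienone, or the vinyl carbon C4 may migrate in place of the acyloxy oxygen. Oxidative cleavage of the electron-rich stilbene double bond is also possible, and bond formation at C8a beside the quaternary carbon may be slow. The fallback places O1 on ring A before the rings are joined and closes the lactone by acyl transfer. It sets out from prenyl bromide 2 and acid 9. 2,4-Dihydroxy-6-methoxybenzaldehyde F1 (purchased) would be O-prenylated with 2 at its non-chelated 4-hydroxyl (K2CO3, acetone) to give 2-hydroxy-6-methoxy-4-[(3-methylbut-2-en-1-yl)oxy]benzaldehyde F2. Claisen rearrangement (N,N-diethylaniline, 190 °C), steered to C3 by the hydrogen-bonded 2-hydroxyl, should pass through 2-hydroxy-6-methoxy-3-(2-methylbut-3-en-2-yl)-4-oxocyclohexa-1,5-diene-1-carbaldehyde F3 to 2,4-dihydroxy-6-methoxy-3-(2-methylbut-3-en-2-yl)benzaldehyde F4. Selective MOM protection of the free 4-hydroxyl (MOMCl, i-Pr2NEt) would give 2-hydroxy-6-methoxy-4-(methoxymethoxy)-3-(2-methylbut-3-en-2-yl)benzaldehyde F5. Perkin–Oglialoro condensation of F5 with acid 9 (Ac2O, Et3N, 110 °C) should then give the coumarin directly, rejoining the route at 13.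

Step 2. The allyl shift may go to the more hindered C3, or continue by a second [3,3] shift to C1 with loss of the formyl group, and the freed phenol may add to the new alkene at high temperature. The fallback builds the C–C bond by cross-coupling and sets out from aldehyde 1. Bromination ortho to the hydroxyl and para to the methoxy group (NBS, MeCN) would give 5-bromo-4-hydroxy-2-methoxybenzaldehyde F6, and MOM protection (MOMCl, i-Pr2NEt) would give 5-bromo-2-methoxy-4-(methoxymethoxy)benzaldehyde F7. A branched-selective (γ) Suzuki–Miyaura coupling with 3-methylbut-2-enylboronic acid pinacol ester (Pd(OAc)2, bulky biaryl dialkylphosphine, K3PO4, THF/H2O) should install the 2-methylbut-3-en-2-yl group and rejoin the route at 6.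

Step 6. Hot acetic anhydride may acetolyse the MOM acetals, and the electron-rich, ortho-substituted aldehyde may condense sluggishly. The fallback uses only basic reagents and sets out from ester 8 and aldehyde 6. The lithium enolate of 8 (LDA, THF, −78 °C) would add to 6 to give methyl 2-[2,4-bis(methoxymethoxy)phenyl]-3-hydroxy-3-[2-methoxy-4-(methoxymethoxy)-5-(2-methylbut-3-en-2-yl)phenyl]propanoate F8 (diastereomer mixture). Mesylation (MsCl, Et3N) would give methyl 2-[2,4-bis(methoxymethoxy)phenyl]-3-[2-methoxy-4-(methoxymethoxy)-5-(2-methylbut-3-en-2-yl)phenyl]-3-(methylsulfonyloxy)propanoate F9. Elimination with DBU would give methyl 2-[2,4-bis(methoxymethoxy)phenyl]-3-[2-methoxy-4-(methoxymethoxy)-5-(2-methylbut-3-en-2-yl)phenyl]prop-2-enoate F10 (E/Z mixture). Saponification (LiOH, THF/MeOH/H2O) would rejoin the route at acid 11, formed together with its isomer 12; both are substrates of step 7.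

**Further compounds**

F1 | step 7 | 2,4-dihydroxy-6-methoxybenzaldehyde | COc1cc(O)cc(O)c1C=O
F2 | step 7 | 2-hydroxy-6-methoxy-4-[(3-methylbut-2-en-1-yl)oxy]benzaldehyde | COc1cc(OCC=C(C)C)cc(O)c1C=O
F3 | step 7 | 2-hydroxy-6-methoxy-3-(2-methylbut-3-en-2-yl)-4-oxocyclohexa-1,5-diene-1-carbaldehyde (racemic, transient) | COC1=CC(=O)C(C(C)(C)C=C)C(O)=C1C=O
F4 | step 7 | 2,4-dihydroxy-6-methoxy-3-(2-methylbut-3-en-2-yl)benzaldehyde | COc1cc(O)c(C(C)(C)C=C)c(O)c1C=O
F5 | step 7 | 2-hydroxy-6-methoxy-4-(methoxymethoxy)-3-(2-methylbut-3-en-2-yl)benzaldehyde | COc1cc(OCOC)c(C(C)(C)C=C)c(O)c1C=O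
F6 | step 2 | 5-bromo-4-hydroxy-2-methoxybenzaldehyde | COc1cc(O)c(Br)cc1C=O
F7 | step 2 | 5-bromo-2-methoxy-4-(methoxymethoxy)benzaldehyde | COc1cc(OCOC)c(Br)cc1C=O
F8 | step 6 | methyl 2-[2,4-bis(methoxymethoxy)phenyl]-3-hydroxy-3-[2-methoxy-4-(methoxymethoxy)-5-(2-methylbut-3-en-2-yl)phenyl]propanoate (diastereomer mixture) | COC(=O)C(c1ccc(OCOC)cc1OCOC)C(O)c1cc(C(C)(C)C=C)c(OCOC)cc1OC
F9 | step 6 | methyl 2-[2,4-bis(methoxymethoxy)phenyl]-3-[2-methoxy-4-(methoxymethoxy)-5-(2-methylbut-3-en-2-yl)phenyl]-3-(methylsulfonyloxy)propanoate (diastereomer mixture) | COC(=O)C(c1ccc(OCOC)cc1OCOC)C(OS(C)(=O)=O)c1cc(C(C)(C)C=C)c(OCOC)cc1OC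
F10 | step 6 | methyl 2-[2,4-bis(methoxymethoxy)phenyl]-3-[2-methoxy-4-(methoxymethoxy)-5-(2-methylbut-3-en-2-yl)phenyl]prop-2-enoate (E/Z mixture) | COC(=O)C(c1ccc(OCOC)cc1OCOC)=Cc1cc(C(C)(C)C=C)c(OCOC)cc1OC
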